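We set this flask beside its nearest neighbour, which has the same charge but no pairing of J into J2.

    J → Q (k1 = 0.00357 /min)
    Z + J → D + J, rate k2*[Z]^2.5*[J]/(1 + ([Z]/Kh2)^2.5) (Kh2 = 15.8 mM, k2 = 8.57 × 10⁵ /M².5/s)
    2 J ⇌ J2, settled at all times (K3 = 50500 /M)

Z 11 mM; J 0.05 mol%

- the form that holds most of the catalyst when 30 % of the Z are converted (J / J2 / Q)
- its share of the catalyst then
- apparent order in J when 30 % of the Z are converted (percent change of the rate of making D for one percent more J charged)

- Our own reckoning counts turnovers. To reach 30 % conversion, each charged catalyst must turn over 600 times.
- Each J makes D more slowly as Z falls. At 30 % conversion its speed is down to 3.82 /s, and it is higher before that.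
- Each J turns into Q at 0.00357 /min, far more slowly than it makes D. So the Q made by then is at most 0.935 % of the catalyst.
- We therefore turn to the pairing balance. The charged catalyst is 0.00550 mM. The pairing number, 2 times the pairing constant times that catalyst, is 0.555.
- Solving the balance, before any Q forms, leaves 71.6 % of the catalyst free. We call this the working share, the fraction of the catalyst standing free as J at balance.
- We therefore expect J to hold most of the catalyst, with J2 outside the working round, as Q is. Differentiating the balance gives an order of 0.779, which is less than one.
- The neighbour has no J2, so, Q apart, its free J equals its charge. We expect it to reach an order of one and to run 1.40 times as fast as this flask at that conversion.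
- The forecast names J, with a share of 71 % and an order of 0.78. It argues that “the monomer–dimer balance makes J rise less than proportionally with the charge”.
- The flask reaches 30 % conversion after 2.55 min. The main form is J: J holds 71.2 %, J2 28.2 % and Q 0.649 %. The order is 0.78.
- The pairing of J into J2 is the largest single effect shown on this rate. This flask makes D at 53.9 mM/h at that conversion. Dividing by the working share gives 75.3 mM/h for the neighbour. The simulated run with the association of 2 J to J2 taken away, both ways, stands at 1.40 times the rate of this flask. With the association of 2 J to J2 taken away, the order is 1.0, against 0.78 in this flask.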